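Unit A is the all-cis (2R,3R,4R) flavan and unit B is the (2S,3R,4R) 2,3-trans-3,4-cis flavan. Cuts, in retrosynthetic order: seven O-benzyl bonds; C3–OH of unit A (re-set through the 3-ketone); C3–O/C2–H of unit A (hydroboration); C2=C3 of ring C of unit A (ring-closing metathesis); the O1–C2 acyl bond; the C4(A)–O bond of the 4-O-4 ether (allylic etherification); then in unit B C3–O/C4–O (dihydroxylation) and C2–aryl (boronate addition).
Enabling feature: in ring C of unit A the row O1–C2(aryl)–C3(OH)–C4(OR) is a benzo-fused C-aryl glycoside. C2 can therefore arrive as the carbonyl carbon of a 4-benzyloxybenzoate on O1, and C3 as the inner carbon of a vinyl group on C4. Both hang ortho to each other on ring A, and methylenation plus metathesis joins them.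
Reason for the order: both C4 centres are 3,4-cis, a relation that capture of a flavan C4 cation does not deliver. The ether is therefore made while C4(A) is the only stereocentre of unit A, and the C4(B)–O bond is never broken.
Forward: ring C of unit B comes from a coumarin and is decorated first; the halves are then joined through the ether; ring C of unit A is closed last, on the full skeleton.
Stereochemistry: C2(B) comes from a chiral dihydroxy-acid catalyst, C3(B)/C4(B) from OsO4 anti to the 2-aryl group, C4(A) from a chiral iridium catalyst, C2(A) from hydroboration anti to the C4 ether, and C3(A) from equatorial hydride delivery to the 3-ketone.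

Key step: step 14

Assumption: in the two catalytic asymmetric steps (8 and 11) the catalyst antipode is defined by the product configuration it has to deliver; both antipodes of the tartaric-acid-derived catalyst and of the phosphoramidite ligand are available.

Step 1
Reactants: 1 2,3,4-trihydroxybenzaldehyde
Product: 2 3,4-bis(benzyloxy)-2-hydroxybenzaldehyde
Conditions: BnBr (2.05 equiv), K2CO3 (2.1 equiv), acetone, reflux
Reagents that add atoms: benzyl bromide, BrCc1ccccc1
Why: Williamson etherification in which the 2-OH, held in a hydrogen bond to the formyl group, is the least nucleophilic phenol and stays free, as in the classical partial alkylation of 2,3,4-trihydroxyaryl carbonyl compounds.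

Step 2
Reactants: 2 3,4-bis(benzyloxy)-2-hydroxybenzaldehyde
Product: 3 3,4-bis(benzyloxy)-2-(triisopropylsilyloxy)benzaldehyde
Conditions: i-Pr3SiOTf, 2,6-lutidine, CH2Cl2, 0 °C to rt
Reagents that add atoms: triisopropylsilyl triflate, CC(C)[Si](OS(=O)(=O)C(F)(F)F)(C(C)C)C(C)C
Why: Silylation of the hindered phenol with the reactive triflate gives a fluoride-labile mask for the future O1 that is orthogonal to benzyl and bulky enough to resist the alkoxide of step 11.

Step 3
Reactants: 3 3,4-bis(benzyloxy)-2-(triisopropylsilyloxy)benzaldehyde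
Product: 4 ethyl (E)-3-[3,4-bis(benzyloxy)-2-(triisopropylsilyloxy)phenyl]prop-2-enoate
Conditions: (EtO)2P(O)CH2CO2Et, NaH, THF, 0 °C to rt
Reagents that add atoms: triethyl phosphonoacetate, CCOC(=O)CP(=O)(OCC)OCC
Why: Horner–Wadsworth–Emmons olefination with a stabilised phosphonate should give the E-cinnamate needed for a syn-configured allyl–iridium intermediate later.

Step 4
Reactants: 4 ethyl (E)-cinnamate
Product: 5 (E)-3-[3,4-bis(benzyloxy)-2-(triisopropylsilyloxy)phenyl]prop-2-en-1-ol
Conditions: i-Bu2AlH (2.2 equiv), CH2Cl2, −78 °C; Rochelle salt work-up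
Reagents that add atoms: none
Why: 1,2-Reduction of a conjugated ester with i-Bu2AlH gives the allylic alcohol without touching the olefin, the benzyl ethers or the aryl silyl ether.

Step 5
Reactants: 5 (E)-cinnamyl alcohol
Product: 6 tert-butyl (E)-3-[3,4-bis(benzyloxy)-2-(triisopropylsilyloxy)phenyl]prop-2-enyl carbonate
Conditions: Boc2O, DMAP (cat.), CH2Cl2, 0 °C to rt
Reagents that add atoms: di-tert-butyl dicarbonate, CC(C)(C)OC(=O)OC(=O)OC(C)(C)C
Why: O-Acylation to the tert-butyl carbonate, chosen because the tert-butoxide it releases in step 11 is too bulky to compete as a nucleophile.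

Step 6
Reactants: 7 7,8-dihydroxycoumarin (daphnetin)
Product: 8 7,8-bis(benzyloxy)coumarin
Conditions: BnBr (2.2 equiv), K2CO3, DMF, rt
Reagents that add atoms: benzyl bromide, BrCc1ccccc1
Why: Williamson etherification of both catechol hydroxyls, the lactone being inert to carbonate base.

Step 7
Reactants: 8 7,8-bis(benzyloxy)coumarin
Product: 10 7,8-bis(benzyloxy)-2-ethoxy-2H-chromene (racemic), via lactol 9 (not isolated)
Conditions: i-Bu2AlH (1.1 equiv), CH2Cl2, −78 °C; Rochelle salt; crude lactol, EtOH, PPTS (cat.), 4 Å MS, rt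
Reagents that add atoms: ethanol, CCO
Why: Partial reduction of the lactone to the lactol and acid-catalysed acetalisation through the benzopyrylium ion is the standard entry to chromene acetals; the acetal carbon is racemic and is erased in step 8.

Step 8
Reactants: 10 7,8-bis(benzyloxy)-2-ethoxy-2H-chromene; 11 4-(benzyloxy)phenylboronic acid
Product: 13 (2R)-7,8-bis(benzyloxy)-2-[4-(benzyloxy)phenyl]-2H-chromene, via diethyl boronate 12 (not isolated)
Conditions: 11, EtOH, 4 Å MS, toluene, rt, then evaporation; 10, tartaric acid mono-N,N-dialkylamide (10 mol %), Ce(OTf)4 (9 mol %), EtOAc, −20 °C, dark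
Reagents that add atoms: ethanol, CCO (its atoms end up only in intermediate 12 and in the borate)
Why: Enantioselective addition of an electron-rich aryl boronate to the benzopyrylium ion from a chromene acetal under chiral dihydroxy acid/lanthanide triflate catalysis, in which the catalyst-bound dioxaborolane delivers the aryl group to one face of C2 and so sets C2 of unit B.

Step 9
Reactants: 13 (2R)-flav-3-ene
Product: 14 (2S,3R,4R)-7,8-bis(benzyloxy)-2-[4-(benzyloxy)phenyl]chromane-3,4-diol
Conditions: OsO4 (2 mol %), NMO, acetone–H2O, 0 °C to rt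
Reagents that add atoms: osmium tetroxide, O=[Os](=O)(=O)=O (oxygen carrier); N-methylmorpholine N-oxide, C[N+]1([O-])CCOCC1; water, O
Why: Catalytic syn-dihydroxylation of a flav-3-ene takes place on the face anti to the 2-aryl group, which sets C3 and C4 together as 2,3-trans-3,4-cis.

Step 10
Reactants: 14 unit B cis-diol
Product: 15 (2S,3R,4R)-3,7,8-tris(benzyloxy)-2-[4-(benzyloxy)phenyl]chroman-4-ol
Conditions: BnBr (1.5 equiv), Ag2O, 2-aminoethyl diphenylborinate (10 mol %), MeCN, 40 °C
Reagents that add atoms: benzyl bromide, BrCc1ccccc1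
Why: Borinic-acid-catalysed regioselective alkylation of a cis-1,2-diol, in which the tetracoordinate borinate activates the diol and the equatorial, less crowded O3 is benzylated while the pseudo-axial benzylic 4-OH next to C5–H stays free.

Step 11
Reactants: 15 unit B 4-ol; 6 allylic tert-butyl carbonate
Product: 16 (2S,3R,4R)-3,7,8-tris(benzyloxy)-2-[4-(benzyloxy)phenyl]-4-{(1S)-1-[3,4-bis(benzyloxy)-2-(triisopropylsilyloxy)phenyl]prop-2-enyloxy}chromane
Conditions: 15, n-BuLi (1.0 equiv), THF, 0 °C; CuI (1.0 equiv); 6 (1.3 equiv), [Ir(cod)Cl]2 (4 mol %), O,O'-(1,1'-binaphthalene-2,2'-diyl) N,N-bis[1-(2-methoxyphenyl)ethyl]phosphoramidite (8 mol %, pre-activated with n-PrNH2), THF, rt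
Reagents that add atoms: none
Why: Iridium-catalysed asymmetric allylic etherification with a copper alkoxide attacks the substituted terminus of the allyl–iridium intermediate, so the branched ether forms with C4 of unit A set by the catalyst (the 2-methoxyphenyl ligand being the one suited to ortho-substituted cinnamyl substrates) while C4 of unit B keeps its C–O bond and its configuration.

Step 12
Reactants: 16 silyl-protected ether; 17 4-(benzyloxy)benzoyl chloride
Product: 19 the O1 4-(benzyloxy)benzoate of the ether (16 in which OSi(i-Pr)3 is replaced by OC(O)C6H4OBn), via phenol 18 (not isolated)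
Conditions: Bu4NF (1.05 equiv), THF, −20 °C; then 17 (2 equiv), DMAP (cat.), −20 °C to rt
Reagents that add atoms: none
Why: Fluoride desilylation followed by acylation of the phenoxide in the same flask installs C2 at the acyl level and keeps the free ortho-hydroxybenzyl ether, which could lose alkoxide to an ortho-quinone methide, from lingering.

Step 13
Reactants: 19 aryl ester
Product: 20 the O1 1-[4-(benzyloxy)phenyl]ethenyl ether (19 in which C=O is replaced by C=CH2)
Conditions: Cp2TiMe2 (3 equiv), toluene, 70 °C, dark; filtration through basic alumina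
Reagents that add atoms: dimethyltitanocene, C[Ti+2]C.c1cc[cH-]c1.c1cc[cH-]c1 (the CH2 group)
Why: Petasis methylenation through thermally generated Cp2Ti=CH2 turns aryl benzoates into 1-aryloxy-1-arylethenes under conditions free of Brønsted and Lewis acid, which the doubly benzylic ether needs, and the ester is the only carbonyl group present.

Step 14
Reactants: 20 enol ether diene
Product: 21 flav-2-ene of unit A: (4S)-7,8-bis(benzyloxy)-2-[4-(benzyloxy)phenyl]-4H-chromen-4-yl ether of 15
Conditions: second-generation Grubbs catalyst RuCl2(=CHPh)(PCy3)(H2IMes) (10 mol %), 1,4-benzoquinone (20 mol %), toluene (2 mM), 80 °C, argon sparge; filtration through Et3N-deactivated silica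
Reagents that add atoms: none
Why: This is ring-closing metathesis of an enol ether with a terminal olefin, the reaction type used for 1-substituted glycals and 4H-chromenes: the ruthenium carbene first exchanges with the unhindered C3 vinyl group, the C3 alkylidene adds across the 1,1-disubstituted enol ether with ruthenium on its CH2 terminus, and cycloreversion forms C2=C3 and releases the methylidene, ethylene being the only by-product. The six-membered ring C closes through a ruthenacyclobutane with the new double bond endocyclic, and the ortho relation of O1 and C4 on ring A holds the two olefins within bonding distance. No stereocentre is created; C4 of unit A is untouched and, now allylic and pseudo-axial, becomes the control element for C2 and C3 in steps 15 to 17. The selectivity needed is initiation at the vinyl group rather than at the enol ether (which would give an inert alkoxy carbene) and no migration of the allylic double bond; the first is secured by the steric and electronic gap between a monosubstituted olefin and a 1,1-disubstituted donor olefin, the second by benzoquinone as hydride scavenger, and no other olefin is present. Because 21 is the C4 ether of a flavylium pseudo-base it is kept strictly acid-free and used at once.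

Step 15
Reactants: 21 flav-2-ene
Product: 23 heptabenzyl dimer whose unit A is (2R,3S,4R) 2,3-trans-3,4-trans and carries a free 3-OH, via C3 borane 22 (not isolated)
Conditions: BH3·THF (3 equiv), THF, 0 °C; then aq NaOH, H2O2, 0 °C
Reagents that add atoms: borane–tetrahydrofuran, [BH3-][O+]1CCCC1 (boron, in 22 only); hydrogen peroxide, OO (the C3 oxygen)
Why: Hydroboration–oxidation of a cyclic aryl enol ether, as for flav-2-enes and 1-aryl glycals, places boron on C3 and adds H and B syn on the face anti to the pseudo-axial C4 ether, which sets C2 (aryl cis to the C4 oxygen) and gives the C3 alcohol with retention, the very electron-rich olefin being expected to react faster in THF than the ether can ionise.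

Step 16
Reactants: 23 trans,trans alcohol
Product: 24 unit A (2R,4R)-flavan-3-one of the dimer
Conditions: Dess–Martin periodinane, pyridine, CH2Cl2, 0 °C to rt
Reagents that add atoms: none
Why: Buffered Dess–Martin oxidation removes the wrongly configured C3 centre under near-neutral conditions, and the ketone already has the more stable 2,4-cis diequatorial arrangement, so there is no drive for epimerisation at C2 or C4.

Step 17
Reactants: 24 flavan-3-one
Product: 25 heptabenzyl ether of the target (unit A 2R,3R,4R and 3-OH free)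
Conditions: LiBH(s-Bu)3 (L-Selectride), THF, −78 °C
Reagents that add atoms: none
Why: Reduction with a bulky trialkylborohydride attacks the ketone equatorially between the equatorial C2 aryl and C4 alkoxy groups and gives the axial 3-OH, that is 2,3-cis-3,4-cis, the tactic used to turn 2,3-trans into 2,3-cis flavan-3-ols.

Step 18
Reactants: 25 heptabenzyl ether
Product: 26 target, (2R,3R,4R)-2-(4-hydroxyphenyl)-4-{[(2S,3R,4R)-3,7,8-trihydroxy-2-(4-hydroxyphenyl)chroman-4-yl]oxy}chromane-3,7,8-triol
Conditions: H2 (1 atm), Pd(OH)2/C, degassed THF–MeOH, rt, stopped when uptake ends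
Reagents that add atoms: none
Why: Neutral catalytic hydrogenolysis cleaves the seven unhindered PhCH2–O bonds faster than the crowded, electron-rich secondary benzylic C2–O1 and C4–O bonds of the flavan rings, as in the deprotection of benzylated flavan-3-ol oligomers, and no stereocentre is touched.

Compound list
1 | 2,3,4-trihydroxybenzaldehyde | O=Cc1ccc(O)c(O)c1O | starting material
2 | 3,4-bis(benzyloxy)-2-hydroxybenzaldehyde | O=Cc1ccc(OCc2ccccc2)c(OCc2ccccc2)c1O | intermediate
3 | 3,4-bis(benzyloxy)-2-(triisopropylsilyloxy)benzaldehyde | O=Cc1ccc(OCc2ccccc2)c(OCc2ccccc2)c1O[Si](C(C)C)(C(C)C)C(C)C | intermediate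
4 | ethyl (E)-3-[3,4-bis(benzyloxy)-2-(triisopropylsilyloxy)phenyl]prop-2-enoate | CCOC(=O)/C=C/c1ccc(OCc2ccccc2)c(OCc2ccccc2)c1O[Si](C(C)C)(C(C)C)C(C)C | intermediate
5 | (E)-3-[3,4-bis(benzyloxy)-2-(triisopropylsilyloxy)phenyl]prop-2-en-1-ol | OC/C=C/c1ccc(OCc2ccccc2)c(OCc2ccccc2)c1O[Si](C(C)C)(C(C)C)C(C)C | intermediate
6 | tert-butyl (E)-3-[3,4-bis(benzyloxy)-2-(triisopropylsilyloxy)phenyl]prop-2-enyl carbonate | CC(C)(C)OC(=O)OC/C=C/c1ccc(OCc2ccccc2)c(OCc2ccccc2)c1O[Si](C(C)C)(C(C)C)C(C)C | intermediate
7 | 7,8-dihydroxycoumarin (daphnetin) | O=c1ccc2ccc(O)c(O)c2o1 | starting material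
8 | 7,8-bis(benzyloxy)coumarin | O=c1ccc2ccc(OCc3ccccc3)c(OCc3ccccc3)c2o1 | intermediate
9 | 7,8-bis(benzyloxy)-2H-chromen-2-ol (lactol, racemic, not isolated) | OC1C=Cc2ccc(OCc3ccccc3)c(OCc3ccccc3)c2O1 | intermediate
10 | 7,8-bis(benzyloxy)-2-ethoxy-2H-chromene (racemic) | CCOC1C=Cc2ccc(OCc3ccccc3)c(OCc3ccccc3)c2O1 | intermediate
11 | 4-(benzyloxy)phenylboronic acid | OB(O)c1ccc(OCc2ccccc2)cc1 | starting material
12 | diethyl [4-(benzyloxy)phenyl]boronate (not isolated) | CCOB(OCC)c1ccc(OCc2ccccc2)cc1 | intermediate
13 | (2R)-7,8-bis(benzyloxy)-2-[4-(benzyloxy)phenyl]-2H-chromene | C1=Cc2ccc(OCc3ccccc3)c(OCc3ccccc3)c2O[C@H]1c1ccc(OCc2ccccc2)cc1 | intermediate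
14 | (2S,3R,4R)-7,8-bis(benzyloxy)-2-[4-(benzyloxy)phenyl]chromane-3,4-diol | O[C@@H]1c2ccc(OCc3ccccc3)c(OCc3ccccc3)c2O[C@@H](c2ccc(OCc3ccccc3)cc2)[C@@H]1O | intermediate
15 | (2S,3R,4R)-3,7,8-tris(benzyloxy)-2-[4-(benzyloxy)phenyl]chroman-4-ol | O[C@@H]1c2ccc(OCc3ccccc3)c(OCc3ccccc3)c2O[C@@H](c2ccc(OCc3ccccc3)cc2)[C@@H]1OCc1ccccc1 | intermediate
16 | 4-O-{(1S)-1-[3,4-bis(benzyloxy)-2-(triisopropylsilyloxy)phenyl]prop-2-enyl} ether of 15 | C=C[C@H](O[C@@H]1c2ccc(OCc3ccccc3)c(OCc3ccccc3)c2O[C@@H](c2ccc(OCc3ccccc3)cc2)[C@@H]1OCc1ccccc1)c1ccc(OCc2ccccc2)c(OCc2ccccc2)c1O[Si](C(C)C)(C(C)C)C(C)C | intermediate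
17 | 4-(benzyloxy)benzoyl chloride | O=C(Cl)c1ccc(OCc2ccccc2)cc1 | starting material
18 | 4-O-{(1S)-1-[3,4-bis(benzyloxy)-2-hydroxyphenyl]prop-2-enyl} ether of 15 (not isolated) | C=C[C@H](O[C@@H]1c2ccc(OCc3ccccc3)c(OCc3ccccc3)c2O[C@@H](c2ccc(OCc3ccccc3)cc2)[C@@H]1OCc1ccccc1)c1ccc(OCc2ccccc2)c(OCc2ccccc2)c1O | intermediate
19 | O1 4-(benzyloxy)benzoate of 18 | C=C[C@H](O[C@@H]1c2ccc(OCc3ccccc3)c(OCc3ccccc3)c2O[C@@H](c2ccc(OCc3ccccc3)cc2)[C@@H]1OCc1ccccc1)c1ccc(OCc2ccccc2)c(OCc2ccccc2)c1OC(=O)c1ccc(OCc2ccccc2)cc1 | intermediate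
20 | O1 1-[4-(benzyloxy)phenyl]ethenyl ether of 18 | C=C[C@H](O[C@@H]1c2ccc(OCc3ccccc3)c(OCc3ccccc3)c2O[C@@H](c2ccc(OCc3ccccc3)cc2)[C@@H]1OCc1ccccc1)c1ccc(OCc2ccccc2)c(OCc2ccccc2)c1OC(=C)c1ccc(OCc2ccccc2)cc1 | intermediate
21 | (4S)-7,8-bis(benzyloxy)-2-[4-(benzyloxy)phenyl]-4H-chromen-4-yl ether of 15 | O(Cc5ccccc5)c1ccc(C2=C[C@H](O[C@@H]4c6ccc(OCc7ccccc7)c(OCc7ccccc7)c6O[C@@H](c6ccc(OCc7ccccc7)cc6)[C@@H]4OCc4ccccc4)c3ccc(OCc5ccccc5)c(OCc5ccccc5)c3O2)cc1 | intermediate
22 | C3 borane of unit A (BH2 trans to the C2 aryl and to the C4 oxygen, not isolated) | O(Cc5ccccc5)c1ccc([C@H]2Oc3c(ccc(OCc5ccccc5)c3OCc5ccccc5)[C@@H](O[C@@H]4c6ccc(OCc7ccccc7)c(OCc7ccccc7)c6O[C@@H](c6ccc(OCc7ccccc7)cc6)[C@@H]4OCc4ccccc4)[C@@H]2B)cc1 | intermediate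
23 | heptabenzyl dimer, unit A (2R,3S,4R), 3-OH free | O(Cc5ccccc5)c1ccc([C@H]2Oc3c(ccc(OCc5ccccc5)c3OCc5ccccc5)[C@@H](O[C@@H]4c6ccc(OCc7ccccc7)c(OCc7ccccc7)c6O[C@@H](c6ccc(OCc7ccccc7)cc6)[C@@H]4OCc4ccccc4)[C@@H]2O)cc1 | intermediate
24 | heptabenzyl dimer, unit A (2R,4R)-flavan-3-one | O(Cc5ccccc5)c1ccc([C@H]2Oc3c(ccc(OCc5ccccc5)c3OCc5ccccc5)[C@@H](O[C@@H]4c6ccc(OCc7ccccc7)c(OCc7ccccc7)c6O[C@@H](c6ccc(OCc7ccccc7)cc6)[C@@H]4OCc4ccccc4)C2=O)cc1 | intermediate
25 | heptabenzyl ether of the target, unit A (2R,3R,4R), 3-OH free | O(Cc5ccccc5)c1ccc([C@H]2Oc3c(ccc(OCc5ccccc5)c3OCc5ccccc5)[C@@H](O[C@@H]4c6ccc(OCc7ccccc7)c(OCc7ccccc7)c6O[C@@H](c6ccc(OCc7ccccc7)cc6)[C@@H]4OCc4ccccc4)[C@H]2O)cc1 | intermediate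
26 | (2R,3R,4R)-2-(4-hydroxyphenyl)-4-{[(2S,3R,4R)-3,7,8-trihydroxy-2-(4-hydroxyphenyl)chroman-4-yl]oxy}chromane-3,7,8-triol | Oc1ccc([C@H]2Oc3c(ccc(O)c3O)[C@@H](O[C@@H]3c4ccc(O)c(O)c4O[C@@H](c4ccc(O)cc4)[C@@H]3O)[C@H]2O)cc1 | target

Total step count: 18. Longest linear sequence: 13 steps (steps 1–5, then 11–18; the branch through steps 6–10 is equally long).

Steps most likely to fail

Step 11. The crowded pseudo-axial alkoxide may attack the ortho-disubstituted allyl–iridium intermediate too slowly. Attack at the unsubstituted terminus, capture by tert-butoxide or loss of catalyst control could then take over. The fallback sets out from 6 and 15, comes back at 16, and reverses the polarity of the union.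
- Carbonate 6 is first substituted under the same iridium catalysis by the small nucleophile KOSiEt3, which gives the branched triethylsilyl ether F1.
- Pyridine-buffered HF·pyridine at 0 °C removes the triethylsilyl group selectively and gives the (S)-allylic alcohol F2.
- Alcohol 15 is converted with phenylmethanethiol and acetic acid into the 4-benzylsulfanyl derivative F3 (either C4 epimer serves).
- F3 is ionised with the thiophile AgBF4 in the presence of 2,6-di-tert-butylpyridine and F2 at low temperature. Capture of the C4 cation of unit B by the oxygen nucleophile on the face trans to the 2-aryl group should give 16.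

Step 15. The Lewis acidic borane may assist ionisation of the C4 ether to the flavylium ion, followed by hydride return and loss of unit B. The hindered trisubstituted olefin may also be attacked with poor facial selectivity. The fallback sets out from 21, comes back at 23, and replaces the electrophilic borane by a nucleophilic boryl–copper species in basic medium.
- Conditions are B2pin2, CuCl (10 mol %), Xantphos, NaOt-Bu and MeOH (2 equiv) in THF at rt.
- Copper adds to the benzylic C2 and boron to C3, syn and anti to the C4 ether. Protonation with retention gives the C3 pinacol boronate F4.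
- NaBO3 in THF–H2O oxidises F4 to 23 with retention.

Step 14. The ruthenium carbene may be trapped on the enol ether as an unreactive alkoxy carbene, the allylic ether may isomerise through ruthenium hydrides, or the product may ionise at 80 °C. The fallback sets out from 19, comes back at 21, and is a direct olefinic ester cyclisation (Takai–Utimoto type).
- Conditions are TiCl4, Zn, PbCl2 (cat.), TMEDA and CH3CHBr2 in THF–CH2Cl2 at 65 °C.
- The low-valent titanium ethylidene exchanges with the C3 vinyl group, and the resulting titanium alkylidene olefinates the O1 ester carbonyl intramolecularly.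
- C2=C3 therefore forms without ruthenium and without the acyclic enol ether 20. This fallback makes no new compound (F0).

Further compounds
F1 | step 11 | (S)-1-[3,4-bis(benzyloxy)-2-(triisopropylsilyloxy)phenyl]prop-2-enyl triethylsilyl ether | C=C[C@H](O[Si](CC)(CC)CC)c1ccc(OCc2ccccc2)c(OCc2ccccc2)c1O[Si](C(C)C)(C(C)C)C(C)C
F2 | step 11 | (S)-1-[3,4-bis(benzyloxy)-2-(triisopropylsilyloxy)phenyl]prop-2-en-1-ol | C=C[C@H](O)c1ccc(OCc2ccccc2)c(OCc2ccccc2)c1O[Si](C(C)C)(C(C)C)C(C)C
F3 | step 11 | (2S,3S)-3,7,8-tris(benzyloxy)-2-[4-(benzyloxy)phenyl]-4-(benzylsulfanyl)chromane (C4 epimers) | c1ccccc1CSC1c2ccc(OCc3ccccc3)c(OCc3ccccc3)c2O[C@@H](c2ccc(OCc3ccccc3)cc2)[C@@H]1OCc1ccccc1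
F4 | step 15 | C3 pinacol boronate of unit A (boron trans to the C2 aryl and to the C4 oxygen) | O(Cc5ccccc5)c1ccc([C@H]2Oc3c(ccc(OCc5ccccc5)c3OCc5ccccc5)[C@@H](O[C@@H]4c6ccc(OCc7ccccc7)c(OCc7ccccc7)c6O[C@@H](c6ccc(OCc7ccccc7)cc6)[C@@H]4OCc4ccccc4)[C@@H]2B2OC(C)(C)C(C)(C)O2)cc1
F0 | step 14 | none | none
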